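**Strategy.** The epoxide carbon Cq carries ring A, one oxygen and two CH2–O arms (the oxirane CH2 and the acetoxymethyl CH2), which is exactly C3 of a 3-aryloxetan-3-ol with its two ring CH2 groups. The route therefore rests on a Norrish–Yang photocyclization of an aryl methoxymethyl ketone: one irradiation joins the carbonyl carbon to the OCH3 carbon, creating the second Cq–CH2 bond and the oxetane ring. The precursor is the ring A ketone ArC(=O)CH2OCH3 that already bears the para pentanoyloxymethyl group and the ortho isobutyrate. The achiral oxetane is then opened enantioselectively by bromide, and the bromohydrin is acetylated and closed to the (S)-epoxide.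

Key step: step 7

Assumption: the target stereocentre is (S) (CIP order O > CH2OAc > oxirane CH2 > aryl), which corresponds to the (2R)-bromohydrin; the sense of induction of the squaramide on this oxetane cannot be predicted safely, so the catalyst antipode that gives the (2R)-bromohydrin is to be fixed by a test run.

**Step 1**
Reactants: 1 methyl 4-bromo-3-hydroxybenzoate
Product: 2 methyl 4-bromo-3-(methoxymethoxy)benzoate
Conditions: MOMCl, i-Pr2NEt, CH2Cl2, 0 °C → rt
Reagents that add atoms: chloromethyl methyl ether (MOMCl), COCCl
Why: Williamson-type O-alkylation of the phenol to its MOM ether; the amine base deprotonates only the phenol and the methyl ester is untouched.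

**Step 2**
Reactants: 2 methyl 4-bromo-3-(methoxymethoxy)benzoate
Product: 3 [4-bromo-3-(methoxymethoxy)phenyl]methanol
Conditions: i-Bu2AlH (2.5 equiv), CH2Cl2, −78 → 0 °C; aq. potassium sodium tartrate
Reagents that add atoms: none
Why: Hydride reduction of the ester to the primary alcohol; the aryl bromide and the MOM acetal are inert to the aluminium hydride at low temperature.

**Step 3**
Reactants: 3 [4-bromo-3-(methoxymethoxy)phenyl]methanol, 4 2-methoxy-N-methoxy-N-methylacetamide
Product: 7 1-[4-(hydroxymethyl)-2-(methoxymethoxy)phenyl]-2-methoxyethan-1-one, via dilithiated aryl alkoxide 5 (not isolated), via lithium aminal adduct 6 (not isolated)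
Conditions: n-BuLi (2.1 equiv), THF, −78 °C; then 4, −78 → −20 °C; AcOH quench
Reagents that add atoms: none
Why: Bromine–lithium exchange followed by Weinreb ketone synthesis: the first equivalent of n-BuLi makes the lithium alkoxide, the second exchanges the bromide next to the chelating MOM oxygen, and the chelated adduct 6 collapses to the ketone only on quench, so no second addition occurs.

**Step 4**
Reactants: 7 1-[4-(hydroxymethyl)-2-(methoxymethoxy)phenyl]-2-methoxyethan-1-one, 8 pentanoyl chloride
Product: 9 [4-(2-methoxyacetyl)-3-(methoxymethoxy)phenyl]methyl pentanoate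
Conditions: Et3N, DMAP (cat.), CH2Cl2, 0 °C
Reagents that add atoms: none
Why: DMAP-catalysed esterification (nucleophilic acyl substitution) at the only free hydroxyl group, the primary benzylic alcohol, so no chemoselectivity question arises.

**Step 5**
Reactants: 9 [4-(2-methoxyacetyl)-3-(methoxymethoxy)phenyl]methyl pentanoate
Product: 10 [3-hydroxy-4-(2-methoxyacetyl)phenyl]methyl pentanoate
Conditions: CF3CO2H, CH2Cl2, H2O (trace), 0 °C → rt
Reagents that add atoms: none
Why: Acid-catalysed acetal cleavage of the aryl MOM ether, helped by the ortho carbonyl; the benzylic ester, the methyl ether and the ketone are stable to trifluoroacetic acid at this temperature.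

**Step 6**
Reactants: 10 [3-hydroxy-4-(2-methoxyacetyl)phenyl]methyl pentanoate, 11 2-methylpropanoyl chloride (isobutyryl chloride)
Product: 12 [4-(2-methoxyacetyl)-3-(2-methylpropanoyloxy)phenyl]methyl pentanoate
Conditions: Et3N, DMAP (cat.), CH2Cl2, 0 °C
Reagents that add atoms: none
Why: DMAP-catalysed O-acylation of the phenol, the only hydroxyl group left; the amine base is too weak to enolize the ketone, so no Baker–Venkataraman acyl shift is expected.

**Step 7**
Reactants: 12 [4-(2-methoxyacetyl)-3-(2-methylpropanoyloxy)phenyl]methyl pentanoate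
Product: 14 [4-(3-hydroxyoxetan-3-yl)-3-(2-methylpropanoyloxy)phenyl]methyl pentanoate, via 1,4-biradical 13 (not isolated)
Conditions: hν (350–365 nm), degassed MeCN (0.02 M), 20 °C
Reagents that add atoms: none
Why: Excitation of the aryl ketone gives, after intersystem crossing, the n,π* triplet, whose oxygen takes a hydrogen from the O–CH3 group through a six-membered transition state (1,5-hydrogen transfer), and the triplet 1,4-biradical 13 couples after spin inversion to join the former carbonyl carbon, now Cq, to the former methyl carbon. The closest known reaction type is the Norrish–Yang photocyclization of α-alkoxyacetophenones to 3-aryloxetan-3-ols. The oxetane ring is closed by radical–radical recombination at the two ends of the chain Cq–CH2–O–CH2. No stereocenter arises, because Cq then carries two identical CH2–O arms and the product has a mirror plane. The step needs hydrogen abstraction at OCH3 only and coupling of 13 in preference to Norrish type 2 cleavage into an enol and formaldehyde: the ether oxygen activates the OCH3 hydrogens, the ortho substituent is an ester with no C–H within reach of the carbonyl oxygen and no phenolic proton for excited-state proton transfer, and hydrogen bonding of the ketyl OH to the ortho ester carbonyl and to acetonitrile should slow the return of hydrogen and favour the folded biradical that couples. Light of 350–365 nm is absorbed only by the ketone n,π* band, so the aryl isobutyrate is not excited and a photo-Fries shift is avoided.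

**Step 8**
Reactants: 14 [4-(3-hydroxyoxetan-3-yl)-3-(2-methylpropanoyloxy)phenyl]methyl pentanoate
Product: 15 [3-(2-methylpropanoyloxy)-4-[3-(trimethylsilyloxy)oxetan-3-yl]phenyl]methyl pentanoate
Conditions: Me3SiCl, imidazole, CH2Cl2, 0 °C → rt
Reagents that add atoms: chlorotrimethylsilane, C[Si](C)(C)Cl
Why: Silyl ether formation at the tertiary alcohol removes the only protic site, so that Me3SiBr cannot release HBr and open the oxetane in a racemic background reaction in step 9.

**Step 9**
Reactants: 15 [3-(2-methylpropanoyloxy)-4-[3-(trimethylsilyloxy)oxetan-3-yl]phenyl]methyl pentanoate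
Product: 17 [4-[(2R)-1-bromo-2,3-dihydroxypropan-2-yl]-3-(2-methylpropanoyloxy)phenyl]methyl pentanoate, via bis(trimethylsilyl) ether 16 (not isolated)
Conditions: chiral tert-leucine arylpyrrolidine-amide squaramide (10 mol %), Me3SiBr (1.5 equiv), t-BuOMe, −78 °C; then 1 M HCl, THF, 0 °C
Reagents that add atoms: bromotrimethylsilane, C[Si](C)(C)Br
Why: Hydrogen-bond-donor-catalysed enantioselective ring opening of a 3,3-disubstituted oxetane: the squaramide binds bromide while the silyl group activates the ring oxygen, and bromide attacks by SN2 one of the two enantiotopic ring CH2 groups, so the catalyst antipode decides which arm becomes CH2Br and thereby sets Cq as (R) without any bond to Cq being broken; dilute acid then hydrolyses both silyl ethers.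

**Step 10**
Reactants: 17 [4-[(2R)-1-bromo-2,3-dihydroxypropan-2-yl]-3-(2-methylpropanoyloxy)phenyl]methyl pentanoate
Product: 18 [4-[(2R)-1-acetoxy-3-bromo-2-hydroxypropan-2-yl]-3-(2-methylpropanoyloxy)phenyl]methyl pentanoate
Conditions: Ac2O, pyridine, CH2Cl2, 0 °C
Reagents that add atoms: acetic anhydride, CC(=O)OC(C)=O
Why: Chemoselective O-acetylation (nucleophilic acyl substitution) of the primary alcohol; the hindered tertiary benzylic alcohol does not react under these conditions and Cq is not touched.

**Step 11**
Reactants: 18 [4-[(2R)-1-acetoxy-3-bromo-2-hydroxypropan-2-yl]-3-(2-methylpropanoyloxy)phenyl]methyl pentanoate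
Product: 19 [4-[(2S)-2-(acetoxymethyl)oxiran-2-yl]-3-(2-methylpropanoyloxy)phenyl]methyl pentanoate
Conditions: Ag2O (1.5 equiv), THF, rt, dark
Reagents that add atoms: none
Why: Silver-assisted intramolecular Williamson etherification (3-exo-tet): monovalent silver pulls off bromide while the tertiary hydroxyl closes onto CH2Br, no free alkoxide forms so the three esters stay in place, and no bond to Cq is broken, so its arrangement is kept (the descriptor changes from R to S only because the CIP ranks of the two CH2 arms are exchanged).

**Compound list**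
1 | methyl 4-bromo-3-hydroxybenzoate | COC(=O)c1ccc(Br)c(O)c1 | starting material
2 | methyl 4-bromo-3-(methoxymethoxy)benzoate | COC(=O)c1ccc(Br)c(OCOC)c1 | intermediate
3 | [4-bromo-3-(methoxymethoxy)phenyl]methanol | OCc1ccc(Br)c(OCOC)c1 | intermediate
4 | 2-methoxy-N-methoxy-N-methylacetamide | COCC(=O)N(C)OC | starting material
5 | lithium [4-lithio-3-(methoxymethoxy)phenyl]methanolate | [Li]OCc1ccc([Li])c(OCOC)c1 | intermediate
6 | dilithium salt of the tetrahedral adduct of 5 with 4, 1-[4-(lithiooxymethyl)-2-(methoxymethoxy)phenyl]-2-methoxy-1-[methoxy(methyl)amino]ethan-1-olate | [Li]OCc1ccc(C(O[Li])(COC)N(C)OC)c(OCOC)c1 | intermediate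
7 | 1-[4-(hydroxymethyl)-2-(methoxymethoxy)phenyl]-2-methoxyethan-1-one | OCc1ccc(C(=O)COC)c(OCOC)c1 | intermediate
8 | pentanoyl chloride | CCCCC(Cl)=O | starting material
9 | [4-(2-methoxyacetyl)-3-(methoxymethoxy)phenyl]methyl pentanoate | CCCCC(=O)OCc1ccc(C(=O)COC)c(OCOC)c1 | intermediate
10 | [3-hydroxy-4-(2-methoxyacetyl)phenyl]methyl pentanoate | CCCCC(=O)OCc1ccc(C(=O)COC)c(O)c1 | intermediate
11 | 2-methylpropanoyl chloride (isobutyryl chloride) | CC(C)C(Cl)=O | starting material
12 | [4-(2-methoxyacetyl)-3-(2-methylpropanoyloxy)phenyl]methyl pentanoate | CCCCC(=O)OCc1ccc(C(=O)COC)c(OC(=O)C(C)C)c1 | intermediate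
13 | 1,4-biradical (hydroxybenzyl carbon and O–CH2 carbon) derived from 12 | CCCCC(=O)OCc1ccc([C](O)CO[CH2])c(OC(=O)C(C)C)c1 | intermediate
14 | [4-(3-hydroxyoxetan-3-yl)-3-(2-methylpropanoyloxy)phenyl]methyl pentanoate (achiral) | CCCCC(=O)OCc1ccc(C2(O)COC2)c(OC(=O)C(C)C)c1 | intermediate
15 | [3-(2-methylpropanoyloxy)-4-[3-(trimethylsilyloxy)oxetan-3-yl]phenyl]methyl pentanoate (achiral) | CCCCC(=O)OCc1ccc(C2(O[Si](C)(C)C)COC2)c(OC(=O)C(C)C)c1 | intermediate
16 | [4-[(2R)-1-bromo-2,3-bis(trimethylsilyloxy)propan-2-yl]-3-(2-methylpropanoyloxy)phenyl]methyl pentanoate | CCCCC(=O)OCc1ccc([C@@](O[Si](C)(C)C)(CO[Si](C)(C)C)CBr)c(OC(=O)C(C)C)c1 | intermediate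
17 | [4-[(2R)-1-bromo-2,3-dihydroxypropan-2-yl]-3-(2-methylpropanoyloxy)phenyl]methyl pentanoate | CCCCC(=O)OCc1ccc([C@@](O)(CO)CBr)c(OC(=O)C(C)C)c1 | intermediate
18 | [4-[(2R)-1-acetoxy-3-bromo-2-hydroxypropan-2-yl]-3-(2-methylpropanoyloxy)phenyl]methyl pentanoate | CCCCC(=O)OCc1ccc([C@@](O)(COC(C)=O)CBr)c(OC(=O)C(C)C)c1 | intermediate
19 | [4-[(2S)-2-(acetoxymethyl)oxiran-2-yl]-3-(2-methylpropanoyloxy)phenyl]methyl pentanoate | CCCCC(=O)OCc1ccc([C@@]2(COC(C)=O)CO2)c(OC(=O)C(C)C)c1 | target

**Step count.** Total: 11 steps. Longest linear sequence: 11 steps (1 → 19).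

**Steps most likely to fail**

Step 7. The biradical may cleave between CH2 and O (Norrish type 2 fragmentation) or hand the hydrogen back instead of coupling, so that little oxetane forms. The fallback builds the oxetane by carbonyl addition instead of photochemistry; it sets out from 1 and comes back at 14. The phenol of 1 is allylated (allyl bromide, K2CO3, DMF) to methyl 4-bromo-3-(prop-2-en-1-yloxy)benzoate F1. The ester is reduced with i-Bu2AlH to [4-bromo-3-(prop-2-en-1-yloxy)phenyl]methanol F2. Treatment with n-BuLi (2.1 equiv, THF, −78 °C) gives lithium [4-lithio-3-(prop-2-en-1-yloxy)phenyl]methanolate F3, which adds to oxetan-3-one to give 3-[4-(hydroxymethyl)-2-(prop-2-en-1-yloxy)phenyl]oxetan-3-ol F4. Acid chloride 8 with pyridine should acylate only the primary alcohol, giving [4-(3-hydroxyoxetan-3-yl)-3-(prop-2-en-1-yloxy)phenyl]methyl pentanoate F5. Zerovalent palladium, Pd(PPh3)4, with morpholine removes the allyl group under neutral conditions to [3-hydroxy-4-(3-hydroxyoxetan-3-yl)phenyl]methyl pentanoate F6. Acid chloride 11 with Et3N at 0 °C then acylates the phenol alone to 14. Allyl is used here instead of MOM because acid could ionize the tertiary benzylic oxetanol.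

Step 9. Discrimination between the two enantiotopic CH2–O bonds may be poor with the ortho-substituted aryl and the silyloxy group on the same carbon, or an uncatalysed opening may erode the selectivity. The fallback replaces catalytic desymmetrization by racemic opening and enzymatic kinetic resolution; it sets out from 15 and comes back at 18. Me3SiBr without catalyst (CH2Cl2, 0 °C) gives the racemic [4-[1-bromo-2,3-bis(trimethylsilyloxy)propan-2-yl]-3-(2-methylpropanoyloxy)phenyl]methyl pentanoate F7, and dilute HCl hydrolyses it to the racemic [4-(1-bromo-2,3-dihydroxypropan-2-yl)-3-(2-methylpropanoyloxy)phenyl]methyl pentanoate F8. A lipase (Burkholderia cepacia lipase or Candida antarctica lipase B, chosen by screening for preference for the R enantiomer) with vinyl acetate in t-BuOMe acetylates the primary hydroxyl of one enantiomer to give 18. It leaves behind [4-[(2S)-1-bromo-2,3-dihydroxypropan-2-yl]-3-(2-methylpropanoyloxy)phenyl]methyl pentanoate F9, which is removed by chromatography.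

Step 11. Silver-assisted loss of bromide from the neopentyl-type CH2Br may be slow, and the neighbouring acetate carbonyl may capture the developing positive charge (acetyl shift to the tertiary oxygen) in place of the hydroxyl. The fallback closes the ring before the acetate is present; it sets out from 17 and comes back at 19. K2CO3 in acetone at rt closes the tertiary hydroxyl onto CH2Br to [4-[(2R)-2-(hydroxymethyl)oxiran-2-yl]-3-(2-methylpropanoyloxy)phenyl]methyl pentanoate F10. The reaction is kept short and non-aqueous to avoid a Payne-type exchange of the two arms. Ac2O and pyridine at 0 °C then acetylate the primary alcohol to 19.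

**Further compounds**
F1 | step 7 | methyl 4-bromo-3-(prop-2-en-1-yloxy)benzoate | COC(=O)c1ccc(Br)c(OCC=C)c1
F2 | step 7 | [4-bromo-3-(prop-2-en-1-yloxy)phenyl]methanol | OCc1ccc(Br)c(OCC=C)c1
F3 | step 7 | lithium [4-lithio-3-(prop-2-en-1-yloxy)phenyl]methanolate | [Li]OCc1ccc([Li])c(OCC=C)c1
F4 | step 7 | 3-[4-(hydroxymethyl)-2-(prop-2-en-1-yloxy)phenyl]oxetan-3-ol | OCc1ccc(C2(O)COC2)c(OCC=C)c1
F5 | step 7 | [4-(3-hydroxyoxetan-3-yl)-3-(prop-2-en-1-yloxy)phenyl]methyl pentanoate | CCCCC(=O)OCc1ccc(C2(O)COC2)c(OCC=C)c1
F6 | step 7 | [3-hydroxy-4-(3-hydroxyoxetan-3-yl)phenyl]methyl pentanoate | CCCCC(=O)OCc1ccc(C2(O)COC2)c(O)c1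
F7 | step 9 | racemic [4-[1-bromo-2,3-bis(trimethylsilyloxy)propan-2-yl]-3-(2-methylpropanoyloxy)phenyl]methyl pentanoate | CCCCC(=O)OCc1ccc(C(O[Si](C)(C)C)(CO[Si](C)(C)C)CBr)c(OC(=O)C(C)C)c1
F8 | step 9 | racemic [4-(1-bromo-2,3-dihydroxypropan-2-yl)-3-(2-methylpropanoyloxy)phenyl]methyl pentanoate | CCCCC(=O)OCc1ccc(C(O)(CO)CBr)c(OC(=O)C(C)C)c1
F9 | step 9 | [4-[(2S)-1-bromo-2,3-dihydroxypropan-2-yl]-3-(2-methylpropanoyloxy)phenyl]methyl pentanoate | CCCCC(=O)OCc1ccc([C@](O)(CO)CBr)c(OC(=O)C(C)C)c1
F10 | step 11 | [4-[(2R)-2-(hydroxymethyl)oxiran-2-yl]-3-(2-methylpropanoyloxy)phenyl]methyl pentanoate | CCCCC(=O)OCc1ccc([C@@]2(CO)CO2)c(OC(=O)C(C)C)c1
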